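**Retrosynthetic overview**

- The strategy rests on ring C, the 4-pyranone: its carbonyl carbon C4 is a single carbon lying between aryl carbon C4a and the C3=C2 pair that carries ring B, and O1 sits on C8a, ortho to C4a.
- Ring A piece: 2,3-dimethoxyphenol 1 is taken through MOM-directed ortho-lithiation/iodination and deprotection to o-iodophenol 5 (ring A with O1).
- Ring B piece: 3-bromo-4,5-dimethoxybenzaldehyde 6 has Br exchanged for OH, is MOM-protected and homologated with the Ohira–Bestmann reagent 10 to arylacetylene 11 (C3, C2, ring B).
- Key disconnection: the C4a–C4, C4–C3 and O1–C2 bonds of ring C, made from 5, 11 and carbon monoxide 12 (C4=O) in one palladium-catalysed operation. Rings A and B are bought; ring C is the only ring formed and is formed last, and MOM removal then gives target 16.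

Key step: step 8

Remark: flavone numbering is used (O1, C2, C3, C4, C4a, C5 to C8, C8a; primed locants for ring B). The target has no stereocentre or stereogenic double bond, so no stereocontrol is needed.

**Route**

Step 1
Reactants: 1 2,3-dimethoxyphenol
Product: 2 1,2-dimethoxy-3-(methoxymethoxy)benzene
Conditions: MOMCl, i-Pr2NEt, CH2Cl2, 0 °C to rt
Reagents that add atoms: chloromethyl methyl ether (MOMCl), COCCl
Why: O-alkylation of the phenol with the reactive alpha-chloro ether (MOM ether formation) under a hindered amine base should be clean and installs the chelating acetal that directs the lithiation in step 2.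

Step 2
Reactants: 2 1,2-dimethoxy-3-(methoxymethoxy)benzene
Product: 4 1-iodo-3,4-dimethoxy-2-(methoxymethoxy)benzene, via aryllithium 3 (not isolated)
Conditions: n-BuLi, THF, 0 °C; then I2, −78 °C to rt
Reagents that add atoms: iodine, II
Why: Directed ortho-metalation, in which the OMOM group outranks the methyl ethers as director and has only one free ortho position (the future C4a), so deprotonation there and electrophilic iodination of aryllithium 3 should place iodine next to the masked phenol.

Step 3
Reactants: 4 1-iodo-3,4-dimethoxy-2-(methoxymethoxy)benzene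
Product: 5 6-iodo-2,3-dimethoxyphenol
Conditions: HCl, MeOH, 40 °C
Reagents that add atoms: none
Why: Acid-catalysed acetal exchange with methanol (MOM cleavage) frees the phenol that becomes O1, while the aryl iodide and the two methyl ethers are inert to dilute HCl.

Step 4
Reactants: 6 3-bromo-4,5-dimethoxybenzaldehyde
Product: 7 3,4-dimethoxy-5-(4,4,5,5-tetramethyl-1,3,2-dioxaborolan-2-yl)benzaldehyde
Conditions: B2pin2, PdCl2(dppf) (cat.; dppf = 1,1'-bis(diphenylphosphino)ferrocene), KOAc, 1,4-dioxane, 85 °C
Reagents that add atoms: bis(pinacolato)diboron, CC1(C)OB(OC1(C)C)B1OC(C)(C)C(C)(C)O1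
Why: Miyaura borylation (oxidative addition of zerovalent palladium into C–Br, acetate-assisted transmetalation with the diboron, reductive elimination) should tolerate the aldehyde because KOAc is a weak, non-nucleophilic base.

Step 5
Reactants: 7 3,4-dimethoxy-5-(4,4,5,5-tetramethyl-1,3,2-dioxaborolan-2-yl)benzaldehyde
Product: 8 3-hydroxy-4,5-dimethoxybenzaldehyde
Conditions: NaBO3·4H2O, THF/H2O, rt
Reagents that add atoms: sodium perborate tetrahydrate (NaBO3·4H2O, dimeric peroxoborate), [Na+].[Na+].O[B-]1(O)OO[B-](O)(O)OO1
Why: Boronate oxidation (peroxide adds to boron, the aryl group shifts from boron to oxygen, the borate ester hydrolyses) should be much faster than any attack on the aldehyde, which has no ortho or para hydroxyl to promote Dakin cleavage.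

Step 6
Reactants: 8 3-hydroxy-4,5-dimethoxybenzaldehyde
Product: 9 3,4-dimethoxy-5-(methoxymethoxy)benzaldehyde
Conditions: MOMCl, i-Pr2NEt, CH2Cl2, 0 °C to rt
Reagents that add atoms: chloromethyl methyl ether (MOMCl), COCCl
Why: MOM ether formation by O-alkylation masks the future 3'-OH with a base-stable acetal that should survive the basic homologation and the amine/CO conditions of the annulation.

Step 7
Reactants: 9 3,4-dimethoxy-5-(methoxymethoxy)benzaldehyde; 10 dimethyl (1-diazo-2-oxopropyl)phosphonate (Ohira–Bestmann reagent)
Product: 11 5-ethynyl-1,2-dimethoxy-3-(methoxymethoxy)benzene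
Conditions: K2CO3, MeOH, rt
Reagents that add atoms: none
Why: Seyferth–Gilbert homologation in its Ohira–Bestmann form, in which methoxide deacetylates 10 to the diazomethylphosphonate anion that converts the non-enolisable aldehyde into the terminal alkyne, the former diazo carbon becoming the terminal CH (the future C3).

Step 8
Reactants: 5 6-iodo-2,3-dimethoxyphenol; 11 5-ethynyl-1,2-dimethoxy-3-(methoxymethoxy)benzene; 12 carbon monoxide
Product: 15 7,8-dimethoxy-2-[3,4-dimethoxy-5-(methoxymethoxy)phenyl]chromen-4-one, via o-hydroxyaryl ynone 13 (not isolated), via beta-diethylamino enone 14 (not isolated)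
Conditions: PdCl2(dppf) (cat.), CO (about 20 bar), Et2NH, 120 °C, autoclave
Reagents that add atoms: none
Why: Carbonylative Sonogashira coupling followed by amine-mediated annulation: zerovalent palladium formed from PdCl2(dppf) inserts into the C–I bond of 5, CO insertion gives an aroylpalladium iodide, and amine-assisted transfer of the acetylide of 11 with reductive elimination gives ynone 13, which creates the C4a–C4 and C4–C3 bonds. Diethylamine then adds to the alkyne carbon remote from the carbonyl to give enaminone 14, and the ortho phenol oxygen attacks this same carbon and expels the amine, forming O1–C2. The closest known reaction type is the copper-free palladium-catalysed three-component coupling of o-iodophenols, CO and terminal arylacetylenes in a secondary amine, which delivers flavones in one operation. Ring C, the only ring closed, forms in a 6-endo mode, formally an intramolecular oxa-Michael addition–elimination on 14. No stereocentre arises and the double-bond geometry of 14 is lost when the pyranone forms. Two selectivities are required: CO insertion before alkynyl transfer, favoured by the electron-rich arylpalladium species, the CO pressure and the absence of copper (otherwise a 2-arylbenzofuran), and six- over five-membered closure, secured by the amine because C2 is the only electrophilic carbon of 14 within reach of the phenol (otherwise an aurone); the C–I bond is the sole reactive halide and the MOM and methyl ethers are inert to amine and CO.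

Step 9
Reactants: 15 7,8-dimethoxy-2-[3,4-dimethoxy-5-(methoxymethoxy)phenyl]chromen-4-one
Product: 16 3'-hydroxy-4',5',7,8-tetramethoxyflavone
Conditions: HCl, MeOH/THF, 50 °C
Reagents that add atoms: none
Why: Acid-catalysed acetal cleavage (MOM removal) should release the 3'-OH selectively, since aryl methyl ethers and the flavone nucleus are stable to HCl in methanol.

**Compound list**

1 | 2,3-dimethoxyphenol | COc1cccc(O)c1OC | starting material
2 | 1,2-dimethoxy-3-(methoxymethoxy)benzene | COCOc1cccc(OC)c1OC | intermediate
3 | [3,4-dimethoxy-2-(methoxymethoxy)phenyl]lithium | [Li]c1ccc(OC)c(OC)c1OCOC | intermediate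
4 | 1-iodo-3,4-dimethoxy-2-(methoxymethoxy)benzene | COCOc1c(I)ccc(OC)c1OC | intermediate
5 | 6-iodo-2,3-dimethoxyphenol | COc1ccc(I)c(O)c1OC | intermediate
6 | 3-bromo-4,5-dimethoxybenzaldehyde | COc1cc(C=O)cc(Br)c1OC | starting material
7 | 3,4-dimethoxy-5-(4,4,5,5-tetramethyl-1,3,2-dioxaborolan-2-yl)benzaldehyde | COc1cc(C=O)cc(B2OC(C)(C)C(C)(C)O2)c1OC | intermediate
8 | 3-hydroxy-4,5-dimethoxybenzaldehyde | COc1cc(C=O)cc(O)c1OC | intermediate
9 | 3,4-dimethoxy-5-(methoxymethoxy)benzaldehyde | COCOc1cc(C=O)cc(OC)c1OC | intermediate
10 | dimethyl (1-diazo-2-oxopropyl)phosphonate (Ohira–Bestmann reagent) | CC(=O)C(=[N+]=[N-])P(=O)(OC)OC | starting material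
11 | 5-ethynyl-1,2-dimethoxy-3-(methoxymethoxy)benzene | C#Cc1cc(OC)c(OC)c(OCOC)c1 | intermediate
12 | carbon monoxide | [C-]#[O+] | starting material
13 | 1-(2-hydroxy-3,4-dimethoxyphenyl)-3-[3,4-dimethoxy-5-(methoxymethoxy)phenyl]prop-2-yn-1-one | COc1ccc(C(=O)C#Cc2cc(OC)c(OC)c(OCOC)c2)c(O)c1OC | intermediate
14 | (E)-3-(diethylamino)-1-(2-hydroxy-3,4-dimethoxyphenyl)-3-[3,4-dimethoxy-5-(methoxymethoxy)phenyl]prop-2-en-1-one (drawn as the expected E isomer; the geometry has no consequence) | CCN(CC)/C(=C/C(=O)c1ccc(OC)c(OC)c1O)c1cc(OC)c(OC)c(OCOC)c1 | intermediate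
15 | 7,8-dimethoxy-2-[3,4-dimethoxy-5-(methoxymethoxy)phenyl]chromen-4-one | COCOc1cc(-c2cc(=O)c3ccc(OC)c(OC)c3o2)cc(OC)c1OC | intermediate
16 | 3'-hydroxy-4',5',7,8-tetramethoxyflavone | COc1cc(-c2cc(=O)c3ccc(OC)c(OC)c3o2)cc(O)c1OC | target

**Step count**

Total step count: 9
Longest linear sequence: 6 steps (steps 4, 5, 6, 7, 8 and 9, from 6 to 16)

**Steps most likely to fail**

1. Step 8. The alkynyl group may transfer to palladium before CO has inserted (direct coupling and cycloisomerisation), diethylamine or a phenol may capture the aroylpalladium species, or the sequence may stall before ring closure or close in the five-membered sense. The fallback builds the same three ring C bonds without palladium or CO; it sets out from 2 (through aryllithium 3) and from 11 and rejoins the route at 16. Aryllithium 3, generated as in step 2, would be quenched with N,N-dimethylformamide to give 3,4-dimethoxy-2-(methoxymethoxy)benzaldehyde F1. Alkyne 11 would be deprotonated with n-BuLi in THF at −78 °C to the lithium acetylide of 11 F2, which should add to F1 to give racemic 1-[3,4-dimethoxy-2-(methoxymethoxy)phenyl]-3-[3,4-dimethoxy-5-(methoxymethoxy)phenyl]prop-2-yn-1-ol F3. Oxidation of this benzylic, propargylic alcohol with MnO2 in CH2Cl2 should give 1-[3,4-dimethoxy-2-(methoxymethoxy)phenyl]-3-[3,4-dimethoxy-5-(methoxymethoxy)phenyl]prop-2-yn-1-one F4. HCl in methanol would remove both MOM groups to give 1-(2-hydroxy-3,4-dimethoxyphenyl)-3-(3-hydroxy-4,5-dimethoxyphenyl)prop-2-yn-1-one F5; any conjugate adduct of HCl or methanol formed here converges in the next operation. Diethylamine in ethanol should then close ring C by the same enaminone addition–elimination and give 16 directly, so step 9 is not needed.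

2. Step 2. Metalation may occur partly at the other open flank of the trioxygenated ring (ortho to the terminal methoxy group) or remain incomplete, so that iodine ends up in the wrong place or starting material is carried on. The fallback uses a stronger directing group; it sets out from 1 and rejoins at 5. Phenol 1 would be acylated with N,N-diethylcarbamoyl chloride and K2CO3 in acetonitrile to give 2,3-dimethoxyphenyl N,N-diethylcarbamate F6. Treatment with s-BuLi and TMEDA in THF at −78 °C should give the ortho-lithiated carbamate [2-(diethylcarbamoyloxy)-3,4-dimethoxyphenyl]lithium F7, which is kept cold to prevent anionic Fries rearrangement. Quenching with I2 should give 6-iodo-2,3-dimethoxyphenyl N,N-diethylcarbamate F8, and hydrolysis with NaOH in aqueous ethanol at reflux followed by acidification should deliver 5.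

3. Step 5. The oxidant may attack the aldehyde (over-oxidation to the acid or Dakin-type loss of the formyl group as the ring becomes more electron-rich), and boron residues may be carried into the phenol. The fallback uses no oxidant; it sets out from 6 and rejoins at 8, replacing steps 4 and 5. Aldehyde 6 would be acetalised with ethylene glycol and catalytic TsOH in toluene (Dean–Stark) to give 2-(3-bromo-4,5-dimethoxyphenyl)-1,3-dioxolane F9. Palladium-catalysed hydroxylation of the aryl bromide (Pd2(dba)3, 2-di-tert-butylphosphino-2',4',6'-triisopropylbiphenyl, KOH, 1,4-dioxane/H2O, 100 °C) should give 5-(1,3-dioxolan-2-yl)-2,3-dimethoxyphenol F10. Aqueous HCl in THF would then hydrolyse the acetal to 8.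

**Further compounds**

F1 | step 8 | 3,4-dimethoxy-2-(methoxymethoxy)benzaldehyde | COCOc1c(C=O)ccc(OC)c1OC
F2 | step 8 | lithium acetylide of 11, {[3,4-dimethoxy-5-(methoxymethoxy)phenyl]ethynyl}lithium | [Li]C#Cc1cc(OC)c(OC)c(OCOC)c1
F3 | step 8 | racemic 1-[3,4-dimethoxy-2-(methoxymethoxy)phenyl]-3-[3,4-dimethoxy-5-(methoxymethoxy)phenyl]prop-2-yn-1-ol | COCOc1c(C(O)C#Cc2cc(OC)c(OC)c(OCOC)c2)ccc(OC)c1OC
F4 | step 8 | 1-[3,4-dimethoxy-2-(methoxymethoxy)phenyl]-3-[3,4-dimethoxy-5-(methoxymethoxy)phenyl]prop-2-yn-1-one | COCOc1c(C(=O)C#Cc2cc(OC)c(OC)c(OCOC)c2)ccc(OC)c1OC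
F5 | step 8 | 1-(2-hydroxy-3,4-dimethoxyphenyl)-3-(3-hydroxy-4,5-dimethoxyphenyl)prop-2-yn-1-one | COc1ccc(C(=O)C#Cc2cc(O)c(OC)c(OC)c2)c(O)c1OC
F6 | step 2 | 2,3-dimethoxyphenyl N,N-diethylcarbamate | CCN(CC)C(=O)Oc1cccc(OC)c1OC
F7 | step 2 | [2-(diethylcarbamoyloxy)-3,4-dimethoxyphenyl]lithium | [Li]c1ccc(OC)c(OC)c1OC(=O)N(CC)CC
F8 | step 2 | 6-iodo-2,3-dimethoxyphenyl N,N-diethylcarbamate | CCN(CC)C(=O)Oc1c(I)ccc(OC)c1OC
F9 | step 5 | 2-(3-bromo-4,5-dimethoxyphenyl)-1,3-dioxolane | COc1cc(C2OCCO2)cc(Br)c1OC
F10 | step 5 | 5-(1,3-dioxolan-2-yl)-2,3-dimethoxyphenol | COc1cc(C2OCCO2)cc(O)c1OC
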